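The oxolane is disconnected at O1–C5, the bond to the benzylic carbon that bears ring B (the trisubstituted phenol). C5 lies para to the phenolic OH of ring B. In the open-chain precursor the C5H2 group is therefore the vinylogous alpha-position of a phenol. DDQ takes a hydride from exactly this site, and the C2 hydroxyl adds to the resulting p-quinone methide. One operation converts an unfunctionalised CH2 into the C5 stereocentre and closes the ring. The precursor is an acyclic 4-arylbutan-1-ol assembled by two hydroboration/Suzuki couplings. C2/C3 come from an anti-selective catalytic allylboration, C4 from substrate-controlled 9-BBN addition, and the side-chain centre from cobalt-catalysed hydroboration.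

Key step: step 9

Remark on the chemistry:
- **Numbering.** The oxolane is numbered O1, C2 (bears ring A, a 4-hydroxyphenyl group), C3, C4, C5 (bears ring B). C1' is the ring B carbon bonded to C5. Ring C is the 4-hydroxyphenyl group of the side chain.
- **Configuration.** In this numbering the target is (2S,3S,4R,5R) with an (R) side-chain centre, that is 2,3-trans, 3,4-cis, 4,5-trans.
- **Assumption.** The sense of induction of the two chiral catalysts (steps 3 and 6) is assigned by analogy with simple benzaldehydes and alpha-methylstyrenes. Both catalysts are available as either antipode.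

Step 1
Reactants: 1 but-2-yne
Product: 2 (Z)-2-(but-2-en-2-yl)-4,4,5,5-tetramethyl-1,3,2-dioxaborolane
Conditions: HBpin, Cp2ZrHCl (5 mol %), Et3N (10 mol %), neat, sealed tube, 60 °C
Reagents that add atoms: pinacolborane, B1OC(C)(C)C(C)(C)O1
Why: Zirconium-catalysed syn-hydroboration of the symmetrical alkyne places H and B on the same side, which fixes the two methyl groups cis and thereby the geometry needed in step 2.

Step 2
Reactants: 2 (Z)-2-(but-2-en-2-yl)-4,4,5,5-tetramethyl-1,3,2-dioxaborolane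
Product: 4 (E)-4,4,5,5-tetramethyl-2-(2-methylbut-2-en-1-yl)-1,3,2-dioxaborolane, via chloromethyl boronate complex 3 (not isolated)
Conditions: BrCH2Cl, n-BuLi, THF, −78 °C to rt
Reagents that add atoms: bromochloromethane, ClCBr
Why: Matteson homologation, in which chloromethyllithium adds to boron and the alkenyl group shifts 1,2 with loss of chloride and retention of the double-bond geometry, so the terminal methyl ends trans to CH2B.

Step 3
Reactants: 4 (E)-4,4,5,5-tetramethyl-2-(2-methylbut-2-en-1-yl)-1,3,2-dioxaborolane; 5 4-(benzyloxy)benzaldehyde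
Product: 7 (1S,2S)-1-[4-(benzyloxy)phenyl]-2,3-dimethylbut-3-en-1-ol, via homoallyl pinacol borate 6 (not isolated)
Conditions: (S)-TRIP phosphoric acid (5 mol %), 4 Å MS, toluene, −30 °C; aq. NaHCO3 work-up
Reagents that add atoms: none
Why: Chiral-phosphoric-acid-catalysed allylboration through a closed chair transition state, in which the (E)-boronate gives the anti C2/C3 pair and the (S)-acid should direct attack to the Si face of the aldehyde, setting (S)-C2 and (S)-C3.

Step 4
Reactants: 8 1-(5-chloro-2-hydroxyphenyl)ethan-1-one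
Product: 9 1-(5-chloro-2-{[tri(propan-2-yl)silyl]oxy}phenyl)ethan-1-one
Conditions: TIPSCl, imidazole, DMF, 40 °C
Reagents that add atoms: chlorotri(propan-2-yl)silane, CC(C)[Si](Cl)(C(C)C)C(C)C
Why: O-silylation masks the ring B phenol with a group that should tolerate ylide, borane and aqueous phosphate and that is orthogonal to the benzyl ethers of rings A and C.

Step 5
Reactants: 9 1-(5-chloro-2-{[tri(propan-2-yl)silyl]oxy}phenyl)ethan-1-one
Product: 10 [4-chloro-2-(prop-1-en-2-yl)phenoxy]tri(propan-2-yl)silane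
Conditions: MePPh3Br, KOtBu, THF, 0 °C to rt
Reagents that add atoms: methyltriphenylphosphonium bromide, C[P+](c1ccccc1)(c1ccccc1)c1ccccc1.[Br-]
Why: Wittig methylenation of an aryl methyl ketone with the unstabilised ylide gives the 1,1-disubstituted aryl alkene needed for the asymmetric hydroboration.

Step 6
Reactants: 10 [4-chloro-2-(prop-1-en-2-yl)phenoxy]tri(propan-2-yl)silane
Product: 11 {4-chloro-2-[(2R)-1-(4,4,5,5-tetramethyl-1,3,2-dioxaborolan-2-yl)propan-2-yl]phenoxy}tri(propan-2-yl)silane
Conditions: HBpin, CoCl2 (2 mol %), chiral iminopyridine-oxazoline ligand (2 mol %), NaBHEt3 (6 mol %), THF, rt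
Reagents that add atoms: pinacolborane, B1OC(C)(C)C(C)(C)O1
Why: Cobalt-hydride-catalysed anti-Markovnikov asymmetric hydroboration of a 1,1-disubstituted aryl alkene, in which the ligand distinguishes aryl from methyl during insertion and sets the (R) side-chain centre while C–Cl stays intact.

Step 7
Reactants: 11 {4-chloro-2-[(2R)-1-(4,4,5,5-tetramethyl-1,3,2-dioxaborolan-2-yl)propan-2-yl]phenoxy}tri(propan-2-yl)silane; 12 1-(benzyloxy)-4-bromobenzene
Product: 13 {2-[(2R)-1-[4-(benzyloxy)phenyl]propan-2-yl]-4-chlorophenoxy}tri(propan-2-yl)silane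
Conditions: Pd2(dba)3 (2.5 mol %), RuPhos (10 mol %), K3PO4, toluene/H2O 10:1, 80 °C
Reagents that add atoms: none
Why: sp3–sp2 Suzuki–Miyaura coupling of a primary alkylboronate, in which the stereocentre is beta to boron and takes no part, and zerovalent palladium inserts into C–Br far faster than into the electron-rich C–Cl bond.

Step 8
Reactants: 7 (1S,2S)-1-[4-(benzyloxy)phenyl]-2,3-dimethylbut-3-en-1-ol; 13 {2-[(2R)-1-[4-(benzyloxy)phenyl]propan-2-yl]-4-chlorophenoxy}tri(propan-2-yl)silane
Product: 16 4-[(2S,3S,4S)-4-[4-(benzyloxy)phenyl]-4-hydroxy-2,3-dimethylbutyl]-2-[(2R)-1-[4-(benzyloxy)phenyl]propan-2-yl]phenol, via bis-9-BBN adduct 14 (not isolated), via coupled TIPS ether 15 (not isolated)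
Conditions: 9-BBN dimer (2.4 equiv B–H), THF, 0 °C to rt; then 13, Pd(OAc)2 (5 mol %), SPhos (10 mol %), aq. K3PO4, THF, 65 °C; then TBAF, rt
Reagents that add atoms: none
Why: 9-BBN first masks the hydroxyl as a bulky borinate and then adds to the 1,1-disubstituted alkene anti to the large C2 substituent in the conformer with C3–H eclipsing the double bond (minimised A(1,3) strain), which sets C4 with the two methyls anti in the zigzag (cis in the later ring), after which a B-alkyl Suzuki–Miyaura coupling joins C5 to ring B and fluoride frees the ring B phenol.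

Step 9
Reactants: 16 4-[(2S,3S,4S)-4-[4-(benzyloxy)phenyl]-4-hydroxy-2,3-dimethylbutyl]-2-[(2R)-1-[4-(benzyloxy)phenyl]propan-2-yl]phenol
Product: 18 4-[(2R,3R,4S,5S)-5-[4-(benzyloxy)phenyl]-3,4-dimethyloxolan-2-yl]-2-[(2R)-1-[4-(benzyloxy)phenyl]propan-2-yl]phenol, via p-quinone methide 17 (not isolated)
Conditions: DDQ (1.05 equiv), 4 Å MS, CH2Cl2, 0 °C to rt
Reagents that add atoms: none
Why: DDQ forms a charge-transfer complex with the only free phenol (ring B) and removes in net terms a hydride from the para-benzylic C5H2 group to give p-quinone methide 17 and the hydroquinone, after which the C2 hydroxyl adds to C5 in an oxa-1,6-conjugate addition and ring B rearomatises. The closest known reaction type is the DDQ-mediated benzylic alkoxylation of 4-alkylphenols and the p-quinone methide cyclisations used for epoxylignans. The oxolane closes 5-exo-trig, because the C5=C1' double bond lies outside the forming ring. C5 is the only new stereocentre: in the envelope-like transition state the flat quinone methide turns away from the C4 methyl, so ring B should end trans to it and cis to ring A, and since the addition is reversible the same trans,cis,trans isomer is also the thermodynamic sink, while C2, C3, C4 and the side-chain centre are untouched. The step needs ring and site selectivity: rings A and C are benzyl ethers that cannot give quinone methides, which should keep C2–H and the side-chain CH2 inert at this temperature, and para-quinone methide formation at the secondary C5–H is preferred over ortho-quinone methide formation at the hindered tertiary side-chain C–H. One equivalent of oxidant and exclusion of water limit further oxidation of 18.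

Step 10
Reactants: 18 4-[(2R,3R,4S,5S)-5-[4-(benzyloxy)phenyl]-3,4-dimethyloxolan-2-yl]-2-[(2R)-1-[4-(benzyloxy)phenyl]propan-2-yl]phenol
Product: 19 4-[(2R,3R,4S,5S)-5-(4-hydroxyphenyl)-3,4-dimethyloxolan-2-yl]-2-[(2R)-1-(4-hydroxyphenyl)propan-2-yl]phenol (CNP0232576.1)
Conditions: H2 (1 atm), palladium on carbon (10 % Pd/C), EtOAc/EtOH, rt
Reagents that add atoms: none
Why: Hydrogenolysis of the two aryl benzyl ethers under one atmosphere should be much faster than cleavage of the hindered ring C–O bonds of the oxolane, and no stereocentre is touched.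

Compound list
1 | but-2-yne | CC#CC | starting material
2 | (Z)-2-(but-2-en-2-yl)-4,4,5,5-tetramethyl-1,3,2-dioxaborolane | C/C=C(\C)B1OC(C)(C)C(C)(C)O1 | intermediate
3 | lithium (chloromethyl)[(Z)-but-2-en-2-yl](pinacolato)borate | [Li+].C/C=C(\C)[B-]1(CCl)OC(C)(C)C(C)(C)O1 | intermediate
4 | (E)-4,4,5,5-tetramethyl-2-(2-methylbut-2-en-1-yl)-1,3,2-dioxaborolane | C/C=C(\C)CB1OC(C)(C)C(C)(C)O1 | intermediate
5 | 4-(benzyloxy)benzaldehyde | O=Cc1ccc(OCc2ccccc2)cc1 | starting material
6 | 2-{(1S,2S)-1-[4-(benzyloxy)phenyl]-2,3-dimethylbut-3-en-1-yloxy}-4,4,5,5-tetramethyl-1,3,2-dioxaborolane | C=C(C)[C@H](C)[C@@H](c1ccc(OCc2ccccc2)cc1)OB1OC(C)(C)C(C)(C)O1 | intermediate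
7 | (1S,2S)-1-[4-(benzyloxy)phenyl]-2,3-dimethylbut-3-en-1-ol (anti) | C=C(C)[C@H](C)[C@@H](c1ccc(OCc2ccccc2)cc1)O | intermediate
8 | 1-(5-chloro-2-hydroxyphenyl)ethan-1-one | CC(=O)c1cc(Cl)ccc1O | starting material
9 | 1-(5-chloro-2-{[tri(propan-2-yl)silyl]oxy}phenyl)ethan-1-one | CC(=O)c1cc(Cl)ccc1O[Si](C(C)C)(C(C)C)C(C)C | intermediate
10 | [4-chloro-2-(prop-1-en-2-yl)phenoxy]tri(propan-2-yl)silane | C=C(C)c1cc(Cl)ccc1O[Si](C(C)C)(C(C)C)C(C)C | intermediate
11 | {4-chloro-2-[(2R)-1-(4,4,5,5-tetramethyl-1,3,2-dioxaborolan-2-yl)propan-2-yl]phenoxy}tri(propan-2-yl)silane | Clc1ccc(O[Si](C(C)C)(C(C)C)C(C)C)c([C@H](C)CB2OC(C)(C)C(C)(C)O2)c1 | intermediate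
12 | 1-(benzyloxy)-4-bromobenzene | Brc1ccc(OCc2ccccc2)cc1 | starting material
13 | {2-[(2R)-1-[4-(benzyloxy)phenyl]propan-2-yl]-4-chlorophenoxy}tri(propan-2-yl)silane | Clc1ccc(O[Si](C(C)C)(C(C)C)C(C)C)c([C@H](C)Cc2ccc(OCc3ccccc3)cc2)c1 | intermediate
14 | 9-[(2S,3S,4S)-4-[4-(benzyloxy)phenyl]-4-(9-borabicyclo[3.3.1]nonan-9-yloxy)-2,3-dimethylbutyl]-9-borabicyclo[3.3.1]nonane | C[C@@H](CB1C2CCCC1CCC2)[C@H](C)[C@@H](c1ccc(OCc2ccccc2)cc1)OB1C2CCCC1CCC2 | intermediate
15 | (1S,2S,3S)-1-[4-(benzyloxy)phenyl]-4-(3-[(2R)-1-[4-(benzyloxy)phenyl]propan-2-yl]-4-{[tri(propan-2-yl)silyl]oxy}phenyl)-2,3-dimethylbutan-1-ol | C[C@@H](Cc1ccc(O[Si](C(C)C)(C(C)C)C(C)C)c([C@H](C)Cc2ccc(OCc3ccccc3)cc2)c1)[C@H](C)[C@@H](c1ccc(OCc2ccccc2)cc1)O | intermediate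
16 | 4-[(2S,3S,4S)-4-[4-(benzyloxy)phenyl]-4-hydroxy-2,3-dimethylbutyl]-2-[(2R)-1-[4-(benzyloxy)phenyl]propan-2-yl]phenol | C[C@@H](Cc1ccc(O)c([C@H](C)Cc2ccc(OCc3ccccc3)cc2)c1)[C@H](C)[C@@H](c1ccc(OCc2ccccc2)cc1)O | intermediate
17 | p-quinone methide: 4-[(2S,3S,4S)-4-[4-(benzyloxy)phenyl]-4-hydroxy-2,3-dimethylbutylidene]-2-[(2R)-1-[4-(benzyloxy)phenyl]propan-2-yl]cyclohexa-2,5-dien-1-one (exocyclic geometry not defined) | C[C@@H](C=C1C=CC(=O)C([C@H](C)Cc2ccc(OCc3ccccc3)cc2)=C1)[C@H](C)[C@@H](c1ccc(OCc2ccccc2)cc1)O | intermediate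
18 | 4-[(2R,3R,4S,5S)-5-[4-(benzyloxy)phenyl]-3,4-dimethyloxolan-2-yl]-2-[(2R)-1-[4-(benzyloxy)phenyl]propan-2-yl]phenol | C[C@@H]1[C@H](C)[C@@H](c2ccc(OCc3ccccc3)cc2)O[C@H]1c1ccc(O)c([C@H](C)Cc2ccc(OCc3ccccc3)cc2)c1 | intermediate
19 | 4-[(2R,3R,4S,5S)-5-(4-hydroxyphenyl)-3,4-dimethyloxolan-2-yl]-2-[(2R)-1-(4-hydroxyphenyl)propan-2-yl]phenol | C[C@@H]1[C@H](C)[C@@H](c2ccc(O)cc2)O[C@H]1c1ccc(O)c([C@H](C)Cc2ccc(O)cc2)c1 | target

Total step count: 10. Longest linear sequence: 7 (steps 4 to 10).

Steps most likely to fail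

1. **Step 9.**
   - What may go wrong: further dehydrogenation of the cyclised phenol at C5. The quinone methide may tautomerise to the styrene, with loss of the C4 centre. Dehydrogenation may also compete at the C2 carbinol or at the tertiary side-chain C–H.
   - Fallback: it separates oxidation from ring closure, sets out from 16 and comes back at 18. DDQ (2.2 equiv) in wet 1,4-dioxane is allowed to run through to the ring-opened 4-hydroxyaryl ketone F1. NaBH4 in MeOH then gives the 1,4-diol F2 as a mixture of C5 epimers. Catalytic PPTS in CH2Cl2 should ionise only the p-hydroxybenzylic C5–OH, so quinone methide 17 forms with no oxidant present and closes to 18.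

2. **Step 6.**
   - What may go wrong: slow insertion or poor enantioface discrimination, because the ortho-silyloxy group twists the aryl ring out of conjugation with the alkene.
   - Fallback: it replaces hydroboration by asymmetric hydrogenation, sets out from 10 and 12 and comes back at 13. Heck arylation (Pd(OAc)2, P(o-tol)3, Et3N, DMF, 100 °C) gives the (E)-1,2-diarylpropene F3. Hydrogenation with [Ir(cod)(tBu-PHOX)]BArF (H2, 50 bar, CH2Cl2) should then deliver 13 directly. This substrate class is the standard one for that catalyst family.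

3. **Step 8.**
   - What may go wrong: poor facial selectivity of the hydroboration when the hydroxyl is masked only as a borinate, and slow oxidative addition into the electron-rich aryl chloride while the alkylborane decays.
   - Fallback: it sets C4 on an isolable compound and forms the C5–ring B bond by Negishi coupling. It sets out from 7 and comes back at 16.
     - TBSCl/imidazole gives the silyl ether F4.
     - 9-BBN gives the B-alkyl borane F5.
     - I2/NaOMe converts F5 into the primary iodide F6, which can be freed from any C4 epimer by chromatography.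
     - Zn dust/LiCl in THF gives the alkylzinc iodide F7.
     - Pd(OAc)2/SPhos couples F7 with 13 to the bis-silyl ether F8.
     - TBAF removes both silyl groups to give 16.

Further compounds
F1 | step 9 | (2R,3S,4S)-4-[4-(benzyloxy)phenyl]-1-{3-[(2R)-1-[4-(benzyloxy)phenyl]propan-2-yl]-4-hydroxyphenyl}-4-hydroxy-2,3-dimethylbutan-1-one | C[C@@H](C(=O)c1ccc(O)c([C@H](C)Cc2ccc(OCc3ccccc3)cc2)c1)[C@H](C)[C@@H](c1ccc(OCc2ccccc2)cc1)O
F2 | step 9 | (2R,3S,4S)-4-[4-(benzyloxy)phenyl]-1-{3-[(2R)-1-[4-(benzyloxy)phenyl]propan-2-yl]-4-hydroxyphenyl}-2,3-dimethylbutane-1,4-diol, both C1 epimers | C[C@@H](C(O)c1ccc(O)c([C@H](C)Cc2ccc(OCc3ccccc3)cc2)c1)[C@H](C)[C@@H](c1ccc(OCc2ccccc2)cc1)O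
F3 | step 6 | {2-[(E)-1-[4-(benzyloxy)phenyl]prop-1-en-2-yl]-4-chlorophenoxy}tri(propan-2-yl)silane | C/C(=C\c1ccc(OCc2ccccc2)cc1)c1cc(Cl)ccc1O[Si](C(C)C)(C(C)C)C(C)C
F4 | step 8 | tert-butyldimethylsilyl ether of 7 | C=C(C)[C@H](C)[C@@H](c1ccc(OCc2ccccc2)cc1)O[Si](C)(C)C(C)(C)C
F5 | step 8 | B-alkyl-9-BBN adduct of F4, new centre as in 14 | C[C@@H](CB1C2CCCC1CCC2)[C@H](C)[C@@H](c1ccc(OCc2ccccc2)cc1)O[Si](C)(C)C(C)(C)C
F6 | step 8 | primary iodide, {(1S,2S,3R)-1-[4-(benzyloxy)phenyl]-4-iodo-2,3-dimethylbutoxy}(tert-butyl)dimethylsilane | C[C@@H](CI)[C@H](C)[C@@H](c1ccc(OCc2ccccc2)cc1)O[Si](C)(C)C(C)(C)C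
F7 | step 8 | alkylzinc iodide from F6 | C[C@@H](C[Zn]I)[C@H](C)[C@@H](c1ccc(OCc2ccccc2)cc1)O[Si](C)(C)C(C)(C)C
F8 | step 8 | tert-butyldimethylsilyl ether of 15 | C[C@@H](Cc1ccc(O[Si](C(C)C)(C(C)C)C(C)C)c([C@H](C)Cc2ccc(OCc3ccccc3)cc2)c1)[C@H](C)[C@@H](c1ccc(OCc2ccccc2)cc1)O[Si](C)(C)C(C)(C)C
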